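**Retrosynthetic overview**
- Target ⇐ late allylic C–H hydroxylation at the side-chain E-methyl (C7′–O); the 3Z ring olefin ⇐ hydroxyl-directed syn-carbomagnesiation (CH3 onto C4) of a 14-membered cycloalkyne.
- The only ring (the 14-membered carbocycle) is closed once, at C13–C14, by intramolecular alkylation of a β-hydroxy sulfone dianion with an allylic bromide; the sulfone is then removed.
- Acyclic precursor ⇐ C2–C3 union of a chiral epoxy sulfone with a C13 hydroxy-enyne (geranyl chloride + propargyl unit, then allylic hydroxylation).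
- Key disconnection: the C1–O bond. The tertiary carbinol stereocentre is created by a catalytic asymmetric α-hydroxylation of a β-sulfonyl aldehyde derived from (R)-citronellal, which supplies C2′.

Assumption: the target is (1S,3Z,7E,11E)-1-[(2R,5E)-7-hydroxy-6-methylhept-5-en-2-yl]-4,8,12-trimethylcyclotetradeca-3,7,11-trien-1-ol, and all locants below (ring C1–C14, side chain C1′–C7′) refer to this name; propargylmagnesium bromide, LDA, n-BuLi and MeMgBr are used as pre-formed solutions.

**Step 1**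
Reactants: 1 (R)-citronellal [(3R)-3,7-dimethyloct-6-enal]
Product: 2 (3R)-3,7-dimethyl-2-methylideneoct-6-enal
Conditions: 37% aq. HCHO, pyrrolidine (10 mol%), EtCO2H (10 mol%), i-PrOH, 45 °C
Reagents that add atoms: formaldehyde, C=O
Why: Amine-catalysed Mannich/elimination α-methylenation of an unbranched aldehyde; the existing stereocentre is not enolisable under these mild conditions and the new CH2 later becomes ring C14.

**Step 2**
Reactants: 2 (3R)-3,7-dimethyl-2-methylideneoct-6-enal
Product: 5 (2R,3R)-3,7-dimethyl-2-[(phenylsulfonyl)methyl]oct-6-ene-1,2-diol, via sulfonyl aldehyde 3 (not isolated), via hydroxy aldehyde 4 (not isolated)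
Conditions: PhSO2Na, AcOH, CH2Cl2/i-PrOH, rt; then cat. A (15 mol%), PhCO2H (15 mol%), 3-phenyl-2-(phenylsulfonyl)oxaziridine, toluene, 0 °C; then NaBH4, MeOH, 0 °C
Reagents that add atoms: sodium benzenesulfinate, [Na+].[O-]S(=O)c1ccccc1; 3-phenyl-2-(phenylsulfonyl)oxaziridine, O=S(=O)(c1ccccc1)N1OC1c1ccccc1
Why: Proposed new method: one-pot sulfa-Michael addition followed by primary-amine-catalysed α-hydroxylation of an α,α-dialkyl aldehyde, which forms the C1–O bond and the only new stereocentre. Both epimers of 3 condense with the new catalyst A (N-(trans-2-aminocyclohexyl)-N′-[3,5-bis(trifluoromethyl)phenyl]squaramide, as whichever antipode gives (2R)-5) to one enamine; the squaramide N–H bonds bind the substrate's own sulfonyl oxygens, fixing the enamine geometry and shielding one face. The N-sulfonyloxaziridine then transfers electrophilic oxygen to the open face under catalyst control, and the isolated olefin is inert to it. The configuration is confirmed against material from the fallback, and NaBH4 reduces the sensitive aldehyde in the same pot. Closest known reaction type: primary-amine-catalysed enantioselective α-hydroxylation of α-aryl α-branched aldehydes with N-sulfonyloxaziridines, and iminium/enamine cascades.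

**Step 3**
Reactants: 5 (2R,3R)-3,7-dimethyl-2-[(phenylsulfonyl)methyl]oct-6-ene-1,2-diol
Product: 6 (2R)-2-[(2R)-6-methylhept-5-en-2-yl]-2-[(phenylsulfonyl)methyl]oxirane
Conditions: PPh3, DIAD, THF, 0 °C → rt
Reagents that add atoms: none
Why: Mitsunobu cyclodehydration activates the primary OH and the tertiary oxygen closes the epoxide, so the carbinol C–O bond is retained; the near-neutral conditions avoid base-induced opening of the β,γ-epoxy sulfone.

**Step 4**
Reactants: 7 geranyl chloride [(2E)-1-chloro-3,7-dimethylocta-2,6-diene]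
Product: 8 (5E)-6,10-dimethylundeca-5,9-dien-1-yne
Conditions: propargylmagnesium bromide, Et2O, 0 °C → rt
Reagents that add atoms: propargylmagnesium bromide, C#CC[Mg]Br
Why: SN2 coupling of a primary allylic chloride with the propargyl Grignard reagent gives the 1,5-enyne with the E olefin intact.

**Step 5**
Reactants: 8 (5E)-6,10-dimethylundeca-5,9-dien-1-yne
Product: 9 (2E,6E)-2,6-dimethylundeca-2,6-dien-10-yn-1-ol
Conditions: SeO2 (10 mol%), t-BuOOH, salicylic acid (10 mol%), CH2Cl2, 0 °C → rt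
Reagents that add atoms: tert-butyl hydroperoxide, CC(C)(C)OO
Why: Riley-type SeO2/t-BuOOH allylic hydroxylation (ene reaction then [2,3]-shift) is selective for the E-methyl of the terminal gem-dimethyl olefin; this carbon becomes ring C13.

**Step 6**
Reactants: 9 (2E,6E)-2,6-dimethylundeca-2,6-dien-10-yn-1-ol; 6 (2R)-2-[(2R)-6-methylhept-5-en-2-yl]-2-[(phenylsulfonyl)methyl]oxirane
Product: 11 (2E,6E,13S,14R)-2,6,14,18-tetramethyl-13-[(phenylsulfonyl)methyl]nonadeca-2,6,17-trien-10-yne-1,13-diol, via dilithio alkynide 10 (not isolated)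
Conditions: 9, n-BuLi (2 equiv), THF, −78 °C; BF3·OEt2; then 6, −78 °C; aq. NH4Cl
Reagents that add atoms: none
Why: Yamaguchi–Hirao alkynylation opens the 2,2-disubstituted epoxide at its CH2 (C2–C3 bond), leaving the carbinol stereocentre untouched (the descriptor changes only through CIP priorities); the BF3-bound alkoxide is not nucleophilic and the weakly basic alkynyl borate does not trigger elimination of the epoxy sulfone.

**Step 7**
Reactants: 11 (2E,6E,13S,14R)-2,6,14,18-tetramethyl-13-[(phenylsulfonyl)methyl]nonadeca-2,6,17-trien-10-yne-1,13-diol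
Product: 12 (6R,7S,13E,17E)-19-bromo-2,6,14,18-tetramethyl-7-[(phenylsulfonyl)methyl]nonadeca-2,13,17-trien-9-yn-7-ol
Conditions: CBr4, PPh3, CH2Cl2, −20 → 0 °C
Reagents that add atoms: carbon tetrabromide, BrC(Br)(Br)Br
Why: Appel bromination converts only the primary allylic alcohol (SN2, no allylic shift at low temperature); the hindered tertiary alcohol is inert.

**Step 8**
Reactants: 12 (6R,7S,13E,17E)-19-bromo-2,6,14,18-tetramethyl-7-[(phenylsulfonyl)methyl]nonadeca-2,13,17-trien-9-yn-7-ol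
Product: 14 (1S,7E,11E)-8,12-dimethyl-1-[(2R)-6-methylhept-5-en-2-yl]-14-(phenylsulfonyl)cyclotetradeca-7,11-dien-3-yn-1-ol (C14 epimers), via dilithio dianion 13 (not isolated)
Conditions: LDA (2.3 equiv), THF, −78 → −40 °C, syringe-pump addition of 12 (final 2 mM); AcOH, −78 °C
Reagents that add atoms: none
Why: Intramolecular SN2 alkylation of the α-sulfonyl carbanion of a β-oxido sulfone dianion with the allylic bromide closes the 14-membered ring at C13–C14; the dianion resists retro-addition and O-alkylation, and the new sulfone-bearing centre is removed in the next step.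

**Step 9**
Reactants: 14 (1S,7E,11E)-8,12-dimethyl-1-[(2R)-6-methylhept-5-en-2-yl]-14-(phenylsulfonyl)cyclotetradeca-7,11-dien-3-yn-1-ol
Product: 15 (1S,7E,11E)-8,12-dimethyl-1-[(2R)-6-methylhept-5-en-2-yl]cyclotetradeca-7,11-dien-3-yn-1-ol
Conditions: 6% Na(Hg), Na2HPO4, MeOH/THF, −20 °C
Reagents that add atoms: none
Why: Buffered dissolving-metal reductive desulfonylation cleaves the non-allylic C–S bond without olefin migration; the free β-hydroxyl is a poor leaving group, so Julia-type elimination is minor, and the alkyne and olefins are inert.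

**Step 10**
Reactants: 15 (1S,7E,11E)-8,12-dimethyl-1-[(2R)-6-methylhept-5-en-2-yl]cyclotetradeca-7,11-dien-3-yn-1-ol
Product: 17 (1S,3Z,7E,11E)-4,8,12-trimethyl-1-[(2R)-6-methylhept-5-en-2-yl]cyclotetradeca-3,7,11-trien-1-ol, via alkenylmagnesium alkoxide 16 (not isolated)
Conditions: MeMgBr (5 equiv), Fe(acac)3 (20 mol%), THF, −20 → 0 °C; then H2O
Reagents that add atoms: methylmagnesium bromide, C[Mg]Br
Why: Iron-catalysed, alkoxide-directed syn-carbomagnesiation of the homopropargylic alcohol delivers CH3 to the distal alkyne carbon (C4) and Mg to C3 through a five-membered chelate; protonation gives the 3Z trisubstituted olefin with the ring carbons cis.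

**Step 11**
Reactants: 17 (1S,3Z,7E,11E)-4,8,12-trimethyl-1-[(2R)-6-methylhept-5-en-2-yl]cyclotetradeca-3,7,11-trien-1-ol
Product: 18 (1S,3Z,7E,11E)-1-[(2R,5E)-7-hydroxy-6-methylhept-5-en-2-yl]-4,8,12-trimethylcyclotetradeca-3,7,11-trien-1-ol
Conditions: SeO2 (10 mol%), t-BuOOH, salicylic acid (10 mol%), CH2Cl2, 0 °C
Reagents that add atoms: tert-butyl hydroperoxide, CC(C)(C)OO
Why: Riley-type SeO2/t-BuOOH allylic hydroxylation attacks the terminal gem-dimethyl olefin faster than the three ring olefins and, through the [2,3]-shift, gives only the E allylic alcohol.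

**Compound list**
1 | (R)-citronellal, (3R)-3,7-dimethyloct-6-enal | O=CC[C@H](C)CCC=C(C)C | starting material
2 | (3R)-3,7-dimethyl-2-methylideneoct-6-enal | O=CC(=C)[C@H](C)CCC=C(C)C | intermediate
3 | (3R)-3,7-dimethyl-2-[(phenylsulfonyl)methyl]oct-6-enal (C2 epimers, not isolated) | O=CC(CS(=O)(=O)c1ccccc1)[C@H](C)CCC=C(C)C | intermediate
4 | (2R,3R)-2-hydroxy-3,7-dimethyl-2-[(phenylsulfonyl)methyl]oct-6-enal (not isolated) | O=C[C@](O)([C@H](C)CCC=C(C)C)CS(=O)(=O)c1ccccc1 | intermediate
5 | (2R,3R)-3,7-dimethyl-2-[(phenylsulfonyl)methyl]oct-6-ene-1,2-diol | OC[C@](O)([C@H](C)CCC=C(C)C)CS(=O)(=O)c1ccccc1 | intermediate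
6 | (2R)-2-[(2R)-6-methylhept-5-en-2-yl]-2-[(phenylsulfonyl)methyl]oxirane | C1O[C@@]1([C@H](C)CCC=C(C)C)CS(=O)(=O)c2ccccc2 | intermediate
7 | geranyl chloride, (2E)-1-chloro-3,7-dimethylocta-2,6-diene | ClC/C=C(\C)CCC=C(C)C | starting material
8 | (5E)-6,10-dimethylundeca-5,9-dien-1-yne | C#CCC/C=C(\C)CCC=C(C)C | intermediate
9 | (2E,6E)-2,6-dimethylundeca-2,6-dien-10-yn-1-ol | C#CCC/C=C(\C)CC/C=C(\C)CO | intermediate
10 | dilithium salt of 9 (lithium alkoxide and lithium alkynide, not isolated) | [Li]C#CCC/C=C(\C)CC/C=C(\C)CO[Li] | intermediate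
11 | (2E,6E,13S,14R)-2,6,14,18-tetramethyl-13-[(phenylsulfonyl)methyl]nonadeca-2,6,17-trien-10-yne-1,13-diol | OC/C(C)=C/CC/C(C)=C/CCC#CC[C@](O)([C@H](C)CCC=C(C)C)CS(=O)(=O)c1ccccc1 | intermediate
12 | (6R,7S,13E,17E)-19-bromo-2,6,14,18-tetramethyl-7-[(phenylsulfonyl)methyl]nonadeca-2,13,17-trien-9-yn-7-ol | BrC/C(C)=C/CC/C(C)=C/CCC#CC[C@](O)([C@H](C)CCC=C(C)C)CS(=O)(=O)c1ccccc1 | intermediate
13 | O,C-dilithio dianion of 12 (lithium alkoxide and α-sulfonyl carbanion, not isolated) | BrC/C(C)=C/CC/C(C)=C/CCC#CC[C@](O[Li])([C@H](C)CCC=C(C)C)C([Li])S(=O)(=O)c1ccccc1 | intermediate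
14 | (1S,7E,11E)-8,12-dimethyl-1-[(2R)-6-methylhept-5-en-2-yl]-14-(phenylsulfonyl)cyclotetradeca-7,11-dien-3-yn-1-ol (C14 epimers) | C1(S(=O)(=O)c2ccccc2)C/C(C)=C/CC/C(C)=C/CCC#CC[C@]1(O)[C@H](C)CCC=C(C)C | intermediate
15 | (1S,7E,11E)-8,12-dimethyl-1-[(2R)-6-methylhept-5-en-2-yl]cyclotetradeca-7,11-dien-3-yn-1-ol | C1C/C(C)=C/CC/C(C)=C/CCC#CC[C@]1(O)[C@H](C)CCC=C(C)C | intermediate
16 | bromomagnesium alkoxide of 17 carrying MgBr at C3, cis to the new C4 methyl (not isolated) | C/C1=C(\[Mg]Br)/C[C@](O[Mg]Br)([C@H](C)CCC=C(C)C)CC/C(C)=C/CC/C(C)=C/CC1 | intermediate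
17 | (1S,3Z,7E,11E)-4,8,12-trimethyl-1-[(2R)-6-methylhept-5-en-2-yl]cyclotetradeca-3,7,11-trien-1-ol | C/C1=C/C[C@](O)([C@H](C)CCC=C(C)C)CC/C(C)=C/CC/C(C)=C/CC1 | intermediate
18 | (1S,3Z,7E,11E)-1-[(2R,5E)-7-hydroxy-6-methylhept-5-en-2-yl]-4,8,12-trimethylcyclotetradeca-3,7,11-trien-1-ol | C/C1=C/C[C@](O)([C@H](C)CC/C=C(\C)CO)CC/C(C)=C/CC/C(C)=C/CC1 | target

**Step count**
Total steps: 11. Longest linear sequence: 9 (steps 1, 2, 3, 6, 7, 8, 9, 10, 11 from 1); the enyne branch (steps 4 and 5) joins at step 6.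

**Steps most likely to fail, with fallbacks**

Step 2 (the proposed new hydroxylation; enamine geometry and facial control on an α,α-dialkyl aldehyde are untested). The fallback sets out from 2 and comes back at 5, using only known chemistry. Luche reduction of 2 (NaBH4, CeCl3·7H2O, MeOH, 0 °C) gives (3R)-3,7-dimethyl-2-methylideneoct-6-en-1-ol F1. Sharpless asymmetric epoxidation of this 2-substituted allylic alcohol (Ti(OiPr)4, D-(−)-diethyl tartrate, t-BuOOH, 4 Å sieves, CH2Cl2, −20 °C) leaves the isolated trisubstituted olefin alone and gives [(2R)-2-[(2R)-6-methylhept-5-en-2-yl]oxiran-2-yl]methanol F2. Opening the epoxide at its CH2 with PhSO2Na (AcOH buffer, DMF/H2O, 60 °C) gives 5.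

Step 8 (macrocyclisation; oligomerisation, elimination of the bromide by LDA or retro-addition of the alkoxide may compete). The fallback sets out from 6 and 8 and comes back at 14; it makes the C13–C14 bond intermolecularly and closes the ring by alkyne metathesis at C3≡C4. C-Methylation of 8 (n-BuLi, MeI, THF) gives (6E)-7,11-dimethyldodeca-6,10-dien-2-yne F3. SeO2/t-BuOOH hydroxylation gives (2E,6E)-2,6-dimethyldodeca-2,6-dien-10-yn-1-ol F4, and CBr4/PPh3 gives (2E,6E)-1-bromo-2,6-dimethyldodeca-2,6-dien-10-yne F5. Epoxide 6 is opened with 1-propynyllithium/BF3·OEt2 to (5S,6R)-6,10-dimethyl-5-[(phenylsulfonyl)methyl]undec-9-en-2-yn-5-ol F6. Its dianion (LDA, 2.2 equiv, THF, −78 °C) is alkylated with F5 at normal concentration to (5S,8E,12E)-8,12-dimethyl-5-[(2R)-6-methylhept-5-en-2-yl]-6-(phenylsulfonyl)octadeca-8,12-diene-2,16-diyn-5-ol F7. Ring-closing alkyne metathesis (molybdenum alkylidyne tris(triarylsilanolate) catalyst, 5 Å sieves, toluene, 80 °C) expels but-2-yne and gives 14.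

Step 11 (late allylic oxidation; the ring olefins may compete and over-oxidation to the enal is possible). The fallback sets out from 17 and comes back at 18. Cross-metathesis of the side-chain isopropylidene group with excess methacrolein (Hoveyda–Grubbs second-generation catalyst, CH2Cl2, 40 °C), to which the hindered ring olefins are far less reactive, gives (2E,6R)-6-[(1S,3Z,7E,11E)-1-hydroxy-4,8,12-trimethylcyclotetradeca-3,7,11-trien-1-yl]-2-methylhept-2-enal F8. Luche reduction (NaBH4, CeCl3·7H2O, MeOH, 0 °C) gives 18.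

**Further compounds**
F1 | step 2 | (3R)-3,7-dimethyl-2-methylideneoct-6-en-1-ol | OCC(=C)[C@H](C)CCC=C(C)C
F2 | step 2 | [(2R)-2-[(2R)-6-methylhept-5-en-2-yl]oxiran-2-yl]methanol | OC[C@]1([C@H](C)CCC=C(C)C)CO1
F3 | step 8 | (6E)-7,11-dimethyldodeca-6,10-dien-2-yne | CC#CCC/C=C(\C)CCC=C(C)C
F4 | step 8 | (2E,6E)-2,6-dimethyldodeca-2,6-dien-10-yn-1-ol | CC#CCC/C=C(\C)CC/C=C(\C)CO
F5 | step 8 | (2E,6E)-1-bromo-2,6-dimethyldodeca-2,6-dien-10-yne | CC#CCC/C=C(\C)CC/C=C(\C)CBr
F6 | step 8 | (5S,6R)-6,10-dimethyl-5-[(phenylsulfonyl)methyl]undec-9-en-2-yn-5-ol | CC#CC[C@](O)([C@H](C)CCC=C(C)C)CS(=O)(=O)c1ccccc1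
F7 | step 8 | (5S,8E,12E)-8,12-dimethyl-5-[(2R)-6-methylhept-5-en-2-yl]-6-(phenylsulfonyl)octadeca-8,12-diene-2,16-diyn-5-ol (C6 epimers) | CC#CC[C@](O)([C@H](C)CCC=C(C)C)C(C/C(C)=C/CC/C(C)=C/CCC#CC)S(=O)(=O)c1ccccc1
F8 | step 11 | (2E,6R)-6-[(1S,3Z,7E,11E)-1-hydroxy-4,8,12-trimethylcyclotetradeca-3,7,11-trien-1-yl]-2-methylhept-2-enal | C/C1=C/C[C@](O)([C@H](C)CC/C=C(\C)C=O)CC/C(C)=C/CC/C(C)=C/CC1
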